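**Plan**

- Retrosynthesis: the two phenolic C–O bonds (O on C1 of the monobromo ring A, O on C1 of the tribromo ring B) are traced back to C–CHO bonds. Both oxygens sit ortho to the ether oxygen on C2 of their ring. These are the positions where a formyl group activates ring A for fluoride displacement and where ortho-formylation of a phenol places one on ring B, so one twofold aryl C→O migration can unveil both hydroxyls.
- Further cuts: the diaryl ether C–O bond (SNAr at the C–F carbon of ring A), the ring B C–CHO bond (ortho-formylation), and the ring B C3–Br bond (ortho-bromination of 3,5-dibromophenol).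
- Forward: both benzene rings are bought. Ring B is brominated and formylated, joined to ring A through the ether oxygen, both formyl groups are oxidised to formates in one operation, and the formates are cleaved. No ring is formed.
- Stereochemistry: the target has no stereocentre and no configurationally stable axis, so nothing has to be set.

Key step: step 4

Remark: the target is achiral (no stereogenic centre; the diaryl ether rotates freely), so the "single enantiomer" is the compound itself. Where one operation performs the same change twice (steps 4 and 5), the singly converted species is listed as the in-flask intermediate, in the order expected from sterics and electronics.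

**Route**

Step 1
Reactants: 1 3,5-dibromophenol
Product: 2 2,3,5-tribromophenol
Conditions: NBS (1.0 equiv, slow addition), i-Pr2NH (10 mol%), CH2Cl2, −20 → 0 °C; dil. HCl work-up
Reagents that add atoms: N-bromosuccinimide, O=C1CCC(=O)N1Br
Why: Amine-mediated ortho-bromination of a phenol, in which the N-bromoamine hydrogen-bonded to the phenol OH delivers bromine to the neighbouring carbon; the two ortho carbons are equivalent, C4 is shielded by two flanking bromines, and one equivalent of NBS at low temperature should limit a second ortho bromination.

Step 2
Reactants: 2 2,3,5-tribromophenol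
Product: 4 3,4,6-tribromo-2-hydroxybenzaldehyde, via salicyl alcohol 3 (not isolated)
Conditions: MgCl2 (2 equiv), Et3N (4 equiv), (CH2O)n (6 equiv), MeCN, reflux; 1 M HCl
Reagents that add atoms: paraformaldehyde (as formaldehyde), C=O
Why: Magnesium-mediated ortho-formylation (Casnati–Skattebøl): the magnesium phenoxide delivers formaldehyde to the only free ortho carbon (C6) to give the salicyl alkoxide 3, which a second formaldehyde oxidises to the aldehyde by Oppenauer-type hydride transfer; ortho-bromophenols are established substrates and the aryl bromides are untouched.

Step 3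
Reactants: 4 3,4,6-tribromo-2-hydroxybenzaldehyde; 5 4-bromo-2-fluorobenzaldehyde
Product: 6 4-bromo-2-(3,5,6-tribromo-2-formylphenoxy)benzaldehyde
Conditions: 5 (1.2 equiv), Cs2CO3 (1.5 equiv), DMF, 90 °C, N2
Reagents that add atoms: none
Why: Nucleophilic aromatic substitution (addition–elimination): the caesium phenoxide of 4 attacks the C–F carbon ortho to the formyl group of 5, which stabilises the Meisenheimer adduct; fluoride leaves far faster than the para bromide, and the ring B bromides stay deactivated while that ring is a phenoxide.

Step 4
Reactants: 6 4-bromo-2-(3,5,6-tribromo-2-formylphenoxy)benzaldehyde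
Product: 8 3,4,6-tribromo-2-[5-bromo-2-(formyloxy)phenoxy]phenyl formate, via formyl monoformate 7 (not isolated)
Conditions: mCPBA (3.0 equiv, dried), CH2Cl2, 0 °C → reflux; aq. Na2S2O3, pH 7 buffer wash; crude 8 taken on
Reagents that add atoms: 3-chloroperbenzoic acid (mCPBA), O=C(OO)c1cccc(Cl)c1
Why: The peracid adds to each formyl carbonyl to give a peroxy hemiacetal (Criegee adduct), in which the aryl group shifts from carbon to the proximal peroxide oxygen as 3-chlorobenzoate leaves, so two aryl C–C bonds are exchanged for aryl C–O bonds (Baeyer–Villiger oxidation of aryl aldehydes, the peracid form of the Dakin reaction). The closest known reaction is the mCPBA oxidation of 2-alkoxy- and 2-aryloxybenzaldehydes to aryl formates. No ring closes and no stereocentre is formed. The step needs aryl migration to win over hydride migration (which would end at carboxylic acids) at both carbonyls; on each ring the ether oxygen ortho to the formyl group donates into the migrating ipso carbon, and on ring B the two ortho substituents add strain to the tetrahedral adduct that aryl migration relieves. Anhydrous, non-basic conditions suppress the hydrate pathway; the less hindered, less electron-poor ring A should react first (7), and excess peracid with gentle heating should drive the ring B carbonyl. Aryl bromides and the diaryl ether are inert to mCPBA.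

Step 5
Reactants: 8 3,4,6-tribromo-2-[5-bromo-2-(formyloxy)phenoxy]phenyl formate
Product: 10 3,4,6-tribromo-2-(5-bromo-2-hydroxyphenoxy)phenol, via hydroxy monoformate 9 (not isolated)
Conditions: K2CO3 (3 equiv), MeOH, 0 °C → rt; 1 M HCl
Reagents that add atoms: none
Why: Base-mediated transesterification (methanolysis) of aryl formates, which are among the most labile esters because the bromophenoxides are good leaving groups; the formate on the more acidic tribromophenol ring is expected to leave first (9), and the aryl bromides and the unactivated diaryl ether should not react at room temperature.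

**Compound list**

1 | 3,5-dibromophenol | Oc1cc(Br)cc(Br)c1 | starting material
2 | 2,3,5-tribromophenol | Oc1cc(Br)cc(Br)c1Br | intermediate
3 | 3,4,6-tribromo-2-(hydroxymethyl)phenol (formed as its magnesium salt, not isolated) | OCc1c(O)c(Br)c(Br)cc1Br | intermediate
4 | 3,4,6-tribromo-2-hydroxybenzaldehyde | O=Cc1c(O)c(Br)c(Br)cc1Br | intermediate
5 | 4-bromo-2-fluorobenzaldehyde | O=Cc1ccc(Br)cc1F | starting material
6 | 4-bromo-2-(3,5,6-tribromo-2-formylphenoxy)benzaldehyde | O=Cc1ccc(Br)cc1Oc1c(C=O)c(Br)cc(Br)c1Br | intermediate
7 | 4-bromo-2-(3,5,6-tribromo-2-formylphenoxy)phenyl formate (not isolated) | O=COc1ccc(Br)cc1Oc1c(C=O)c(Br)cc(Br)c1Br | intermediate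
8 | 3,4,6-tribromo-2-[5-bromo-2-(formyloxy)phenoxy]phenyl formate | O=COc1ccc(Br)cc1Oc1c(OC=O)c(Br)cc(Br)c1Br | intermediate
9 | 4-bromo-2-(3,5,6-tribromo-2-hydroxyphenoxy)phenyl formate (not isolated) | O=COc1ccc(Br)cc1Oc1c(O)c(Br)cc(Br)c1Br | intermediate
10 | 3,4,6-tribromo-2-(5-bromo-2-hydroxyphenoxy)phenol | Oc1ccc(Br)cc1Oc1c(O)c(Br)cc(Br)c1Br | target
11 | 2,4-dibromo-6-nitroaniline (used only in the fallback to step 1) | Nc1c(Br)cc(Br)cc1[N+](=O)[O-] | starting material

**Step count and risks**

Total step count: 5. Longest linear sequence: 5 steps (1 → 10); 5 enters at step 3.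

Steps most likely to fail:

1. Step 4. Hydride instead of aryl migration at the hindered, electron-poor ring B carbonyl would divert material to carboxylic acids, or the oxidation could stall after the first formyl group. The fallback replaces hydride by methyl as the competing migrating group. It sets out from 6. Addition of MeMgBr (2.5 equiv, THF, −78 °C, where aryl bromides do not exchange) should give 1-[4-bromo-2-[3,5,6-tribromo-2-(1-hydroxyethyl)phenoxy]phenyl]ethanol F1 as a diastereomer mixture. Dess–Martin oxidation (CH2Cl2, rt) should give 1-[2-(2-acetyl-5-bromophenoxy)-3,4,6-tribromophenyl]ethanone F2. Baeyer–Villiger oxidation with CF3CO3H (TFAA, urea·H2O2, Na2HPO4, CH2Cl2), in which aryl migrates in preference to methyl even on electron-poor rings, should give 2-(2-acetoxy-5-bromophenoxy)-3,4,6-tribromophenyl acetate F3. Methanolysis under the conditions of step 5 brings the sequence back to the route at 10.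

2. Step 3. Ether formation by a hindered phenoxide conjugated to its own carbonyl may be slow, and displacement of formyl-activated bromides could compete and lead to oligomeric ethers. The fallback lowers the oxidation level of ring B during the coupling. It sets out from 4, which NaBH4 (MeOH/THF, 0 °C) should reduce to 3, here isolated. The more nucleophilic phenoxide of 3, on a ring that no longer activates its bromides, is coupled with 5 (Cs2CO3, DMF, 70 °C; only the phenol is deprotonated) to give 4-bromo-2-[3,5,6-tribromo-2-(hydroxymethyl)phenoxy]benzaldehyde F4. Activated MnO2 (CH2Cl2, rt) then oxidises the benzylic alcohol, and the sequence comes back to the route at 6.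

3. Step 1. Over-bromination at the second ortho carbon and some para attack could give mixtures that are hard to separate. The fallback fixes the bromine pattern through the substitution of an aniline instead of through selectivity. It sets out from 11, the second commercial starting material, used in place of 1. Diazotisation (NaNO2, conc. H2SO4/AcOH, 0–10 °C) gives 2,4-dibromo-6-nitrobenzenediazonium hydrogensulfate F5 (not isolated), and a Sandmeyer reaction (CuBr, 48% HBr, 60 °C) should give 1,2,5-tribromo-3-nitrobenzene F6. Reduction with Fe/NH4Cl (EtOH/H2O, 80 °C), which leaves aryl bromides intact, should give 2,3,5-tribromoaniline F7. Diazotisation to 2,3,5-tribromobenzenediazonium hydrogensulfate F8 (not isolated) and hydrolysis in hot aqueous H2SO4 then gives the phenol, and the sequence comes back to the route at 2.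

**Further compounds**

F1 | step 4 | 1-[4-bromo-2-[3,5,6-tribromo-2-(1-hydroxyethyl)phenoxy]phenyl]ethanol (mixture of diastereomers) | CC(O)c1ccc(Br)cc1Oc1c(C(C)O)c(Br)cc(Br)c1Br
F2 | step 4 | 1-[2-(2-acetyl-5-bromophenoxy)-3,4,6-tribromophenyl]ethanone | CC(=O)c1ccc(Br)cc1Oc1c(C(C)=O)c(Br)cc(Br)c1Br
F3 | step 4 | 2-(2-acetoxy-5-bromophenoxy)-3,4,6-tribromophenyl acetate | CC(=O)Oc1ccc(Br)cc1Oc1c(OC(C)=O)c(Br)cc(Br)c1Br
F4 | step 3 | 4-bromo-2-[3,5,6-tribromo-2-(hydroxymethyl)phenoxy]benzaldehyde | O=Cc1ccc(Br)cc1Oc1c(CO)c(Br)cc(Br)c1Br
F5 | step 1 | 2,4-dibromo-6-nitrobenzenediazonium hydrogensulfate (not isolated) | N#[N+]c1c(Br)cc(Br)cc1[N+](=O)[O-].OS(=O)(=O)[O-]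
F6 | step 1 | 1,2,5-tribromo-3-nitrobenzene | O=[N+]([O-])c1cc(Br)cc(Br)c1Br
F7 | step 1 | 2,3,5-tribromoaniline | Nc1cc(Br)cc(Br)c1Br
F8 | step 1 | 2,3,5-tribromobenzenediazonium hydrogensulfate (not isolated) | N#[N+]c1cc(Br)cc(Br)c1Br.OS(=O)(=O)[O-]
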